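The runs are calculated for an exercise; noise was put on by code.

all flasks: starting material 0.31 M; capture agent 0.0155 M; free catalyst 0.62 mM

| charge | reagent | remark |
|---|---|---|
| blue | 0.23 M | run made earlier |
| amber | 0.35 M | run made earlier |
| flask | 0.465 M |  |

- blue (time / min: target / %): 10.0: 11; 25.0: 19; 50.0: 27; 80.0: 26
- amber (time / min: target / %): 10.0: 11; 25.0: 21; 50.0: 25; 80.0: 27

(standard deviation of a reading: 1.5 percentage points)

- apparent order in free catalyst when 5.0% of the starting material are converted (percent change of the rate of making target for one percent more free catalyst charged)
- apparent order in reagent when 5.0% of the starting material are converted (percent change of the rate of making target for one percent more reagent charged)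

- no earlier run changes the charge of free catalyst; that part of a forecast is a guess

1. If target stops rising while reagent and starting material remain, the number to know is how much target the catalyst charge can make. The late readings of blue and amber average 26.2%. This mean, with the scatter of its readings, is the estimate used here of the capacity Q, the target made before the catalyst charge is lost from its round (a turnover number, counted in target). Blue's reagent charge of 0.23 M stands above the 0.0814 M of target that Q means.

2. Suppose each round risks the catalyst equally. Working catalyst then falls in step with target, and at target level X the rate follows the charge times (1 − X/Q). If Q also grows in proportion to the charge, which is a guess, the order in free catalyst at the charge used is 1/(1 − X/Q).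

3. Q need not be known closely: amber's late readings alone, 25% and 27%, give orders of 1.25 and 1.23. The proportion guess weighs more, since in this reckoning a Q held fixed gives order 1, and that shift exceeds the gap between amber's two orders.

4. The reagent order depends on the readings. Amber and blue differ by 2 percentage points at 25.0 min, against a scatter of 1.5 points per reading. That pair gives 0.238, and the pair at 10.0 min gives 0.

5. The reckoning here gives 1.24 in free catalyst and about 0.238 in reagent. The forecast, holding that "the plateau scales with catalyst", gives 1.1 (0.7 to 1.5) and 0.1 (−0.15 to 0.4), both lower.

6. The flask's mechanism:

    starting material + free catalyst ⇌ catalyst intermediate A (K = 4.10 L mol⁻¹, k = 700 L mol⁻¹ min⁻¹)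
    capture agent + catalyst intermediate C → trapped intermediate (k = 13.0 L mol⁻¹ min⁻¹)
    reagent + catalyst intermediate A → catalyst intermediate B (k = 130 L mol⁻¹ min⁻¹)
    catalyst intermediate C → free catalyst + target (k = 28.0 min⁻¹)
    catalyst intermediate B ⇌ released group + catalyst intermediate C (K = 0.110 M, k = 33.0 min⁻¹)

The flask gives 1.2 in free catalyst and 0.30 in reagent. At 2.79 min, 27.3% of its catalyst stood as catalyst intermediate B. At 0.150 h the flask held 12.3% target, which is 46.9% of the Q estimated from blue and amber, and trapped intermediate held 44.0% of the catalyst.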